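**Plan**
- Retrosynthesis cuts, in order: the formate and the pyranone C–C11 bond (reductive Knoevenagel at the C9 aldehyde), the C8 methylidene, the gem-dimethyl carbinol (from an ester), the C4–C5 bond of ring A (one-carbon ring enlargement of a cis-hydrindan-1-ol), the carbinol–alkenyl bond, and C9–C10 plus C5–C6 of ring B (Diels–Alder).
- Forward: ring B and the cyclopentanone arise together from 3-methylcyclopentenone and a 2-silyloxydiene; an ester-bearing 1,1-disubstituted alkenyl group is added to the ketone; ring A arises by ring enlargement; then methylidene, side chain, pyranone, formate.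
- Enabling feature: in ring A the quaternary, chain-bearing C4 lies between ring-fusion C5–H and carbinol carbon C3, so C4 can be inserted between them as the internal alkene carbon on C1 of a cyclopentanol, the C1–C7a bond migrating to it.
- The shift is triggered by Br+ rather than H+, because protic acid would ionise the tertiary allylic alcohol; the C–Br bond is reduced to C–H in the next step.
- Stereochemistry: C5/C9/C10 relative configuration from the endo Diels–Alder; absolute configuration by separating (R,R)-butanediol ketal diastereomers; C4 in the shift (retention at C5, rotamer control by allylic strain); C3 by equatorial hydride delivery.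

Key step: step 8

Remark (numbering): hydrindanes are numbered as indanes (C1 carbonyl/carbinol, C3a methyl, C4 CH2OBn, C5 ketal, C7a H); decalins as C1–C10 with C3 oxygenated, C4 quaternary, C5 ring-fusion CH, C8 ketal/methylidene, C9 bearing C11, C10 ring-fusion C–CH3.
Remark (assumption): compounds up to 7 are racemic; the absolute configuration is fixed in step 5 on the assumption that the two diastereomeric (R,R)-butanediol ketals separate on silica or by crystallisation.

**Route**

Step 1
Reactants: 1 3-(benzyloxy)propanal; 2 vinylmagnesium bromide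
Product: 3 rac-5-(benzyloxy)pent-1-en-3-ol
Conditions: THF, −78 → 0 °C; aq. NH4Cl
Reagents that add atoms: none
Why: Grignard 1,2-addition of a vinyl nucleophile to an unhindered aldehyde; the racemic carbinol centre is removed by oxidation in step 2.

Step 2
Reactants: 3 rac-5-(benzyloxy)pent-1-en-3-ol
Product: 4 5-(benzyloxy)pent-1-en-3-one
Conditions: Dess–Martin periodinane, NaHCO3, CH2Cl2, 0 °C → rt; used crude
Reagents that add atoms: none
Why: Dess–Martin oxidation of a secondary allylic alcohol under buffered, non-basic conditions that should not eliminate the β-benzyloxy group.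

Step 3
Reactants: 4 5-(benzyloxy)pent-1-en-3-one
Product: 5 (Z)-5-(benzyloxy)-3-(tert-butyldimethylsilyloxy)penta-1,3-diene
Conditions: TBSOTf, Et3N, Et2O, −78 → 0 °C
Reagents that add atoms: tert-butyldimethylsilyl triflate, CC(C)(C)[Si](C)(C)OS(=O)(=O)C(F)(F)F
Why: Soft enolisation (silyl triflate/amine) of the only enolisable side gives the 2-silyloxydiene, the Z enol ether (CH2OBn on the outside of the s-cis diene) being the usual kinetic product.

Step 4
Reactants: 5 (Z)-silyloxydiene; 6 3-methylcyclopent-2-en-1-one
Product: 7 rac-cis-hydrindanone silyl enol ether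
Conditions: Tf2NH (10 mol %), CH2Cl2, −78 → −40 °C; Et3N quench
Reagents that add atoms: none
Why: Triflimide (silylium)-catalysed Diels–Alder reaction of a hindered β-methyl enone with a 2-silyloxydiene (concerted or Mukaiyama–Michael/Michael): the enol-ether β-carbon bonds to the enone β-carbon, the ring fusion is necessarily cis, and the endo transition state puts the outside CH2OBn cis to the cyclopentanone carbons and so trans to the angular methyl.

Step 5
Reactants: 7 rac-cis-hydrindanone silyl enol ether; 8 (2R,3R)-butane-2,3-diol
Product: 9 cis-hydrindan-1-one C5 (4R,5R)-dimethyldioxolane ketal (single enantiomer)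
Conditions: diol (3 equiv), CSA (10 mol %), CH2Cl2, 0 °C → rt; chromatographic separation of the two diastereomers
Reagents that add atoms: none
Why: Acid-catalysed transketalisation of the silyl enol ether (C-protonation, then capture of the oxocarbenium ion by the diol) is much faster than ketalisation of the cyclopentanone and leaves C4 untouched; the C2-symmetric diol adds no stereocentre, so the two enantiomers of 7 become two separable diastereomers, which fixes the absolute configuration.

Step 6
Reactants: 10 methyl pent-4-ynoate
Product: 11 methyl 4-iodopent-4-enoate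
Conditions: NaI, TMSCl, H2O, MeCN, rt
Reagents that add atoms: sodium iodide, [Na+].[I-]
Why: Markovnikov hydroiodination of a terminal alkyne by HI generated in the flask gives the 2-iodo-1-alkene.

Step 7
Reactants: 11 methyl 4-iodopent-4-enoate; 9 ketal ketone
Product: 13 tertiary allylic alcohol (alkenyl cis to H-7a), via alkenylmagnesium chloride 12 (not isolated)
Conditions: i-PrMgCl·LiCl, THF, −40 °C; then LaCl3·2LiCl, 9, −40 → −10 °C; AcOH quench at −20 °C
Reagents that add atoms: none
Why: Iodine–magnesium exchange with the turbo-Grignard reagent tolerates the ester at −40 °C and the lanthanum-mediated 1,2-addition suppresses enolisation; the nucleophile enters the cis-hydrindanone from its convex face (anti to the cyclohexane ring), so the alkenyl group ends cis to H-7a, and the cold quench avoids lactonisation of the alkoxide.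

Step 8
Reactants: 13 tertiary allylic alcohol
Product: 15 4-(bromomethyl) cis-decal-3-one, via hydroxycarbenium ion 14 (not isolated)
Conditions: NBS (1.05 equiv), CH2Cl2, −20 → 0 °C, dark
Reagents that add atoms: N-bromosuccinimide, O=C1CCC(=O)N1Br
Why: Br+ adds to the terminal CH2 of the 1,1-disubstituted alkene and, as charge builds on the tertiary alkene carbon, the C1–C7a bond migrates to it anti to bromine in a suprafacial 1,2-shift with retention at C7a, after which hydroxycarbenium ion 14 loses its proton to succinimide anion to give the C3 ketone; the closest known reaction type is the halonium-induced semipinacol rearrangement of tertiary allylic alcohols with cycloalkanol ring expansion. Ring A is formed by ring enlargement, the alkene carbon being inserted into the C1–C7a bond of the cyclopentane (a 1,2-alkyl shift, so no cyclisation mode applies). The new quaternary C4 is set by the face of the alkene carbon that C7a reaches: with the alkenyl group on the convex face, the reactive rotamer holds the C1–C7a bond parallel to the π system, and allylic 1,2-strain places the small C1–O bond rather than ring C2H2 next to the ester chain, so the chain should end equatorial and trans to H-5 and CH2Br cis to H-5, while C5 (old C7a) keeps its configuration and carries the cis fusion into the decalin. The step needs migration of C7a rather than C2, which the higher migratory aptitude of the more substituted ring-fusion carbon secures, and it needs the shift to outrun capture of the bromonium ion by the ester carbonyl, which stays reversible in a non-nucleophilic solvent at low temperature.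

Step 9
Reactants: 15 4-(bromomethyl) cis-decal-3-one
Product: 16 4-methyl cis-decal-3-one
Conditions: Bu3SnH (3 equiv, ≥1 M), (PhSe)2 (10 mol %), AIBN, benzene, 80 °C
Reagents that add atoms: none
Why: Radical-chain reduction of the neopentyl bromide with tin hydride, where the high hydride concentration and catalytic benzeneselenol trap the primary β-keto radical before a 1,2-acyl (Dowd–Beckwith) shift; no stereocentre is touched.

Step 10
Reactants: 16 4-methyl cis-decal-3-one
Product: 17 3,8-diketone
Conditions: TsOH·H2O (10 mol %), THF–H2O, 40 °C, short reaction time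
Reagents that add atoms: water, O
Why: Acid-catalysed ketal hydrolysis at a stage where only ester, ketone and benzyl ether are present; it is kept mild and short because C9 is now α to a ketone and carries a β-benzyloxy group.

Step 11
Reactants: 17 3,8-diketone
Product: 18 8-methylidene-3-ketone
Conditions: Zn, CH2Br2, TiCl4, THF/CH2Cl2, 0 °C → rt
Reagents that add atoms: dibromomethane, BrCBr
Why: Takai–Lombardo methylenation is non-basic (no C9 epimerisation or β-elimination) and should select the C8 ketone over the α-quaternary C3 ketone and the ester.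

Step 12
Reactants: 18 8-methylidene-3-ketone
Product: 20 3-O-triethylsilyl ether methyl ester, via lithium alkoxide 19 (not isolated)
Conditions: L-Selectride, THF, −78 °C; then TESOTf, −78 → −20 °C
Reagents that add atoms: triethylsilyl triflate, CC[Si](CC)(CC)OS(=O)(=O)C(F)(F)F
Why: L-Selectride reduces the hindered cyclohexanone by equatorial attack, because the axial approach is blocked by C6 of the cis-fused ring; hydride therefore comes from the face carrying the C4 methyl, giving the C3 oxygen cis to the C4 chain, and the alkoxide is silylated in the flask before it can lactonise onto the ester.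

Step 13
Reactants: 20 3-O-triethylsilyl ether methyl ester
Product: 22 tertiary alcohol, via methyl ketone 21 (not isolated)
Conditions: MeMgBr (4 equiv), THF, 0 °C → rt
Reagents that add atoms: methylmagnesium bromide, C[Mg]Br
Why: Double Grignard addition to the methyl ester through the methyl ketone gives the gem-dimethyl carbinol; the silyl ether, benzyl ether and alkene are inert.

Step 14
Reactants: 22 tertiary alcohol
Product: 23 primary alcohol (C11–OH)
Conditions: LiDBB, THF, −78 °C; aq. NH4Cl
Reagents that add atoms: none
Why: Reductive debenzylation with lithium di-tert-butylbiphenylide cleaves the benzyl ether without reducing the isolated 1,1-disubstituted alkene, which hydrogenolysis would, and leaves the silyl ether.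

Step 15
Reactants: 23 primary alcohol
Product: 24 C9 aldehyde
Conditions: Dess–Martin periodinane, NaHCO3, CH2Cl2, 0 °C; used at once
Reagents that add atoms: none
Why: Buffered Dess–Martin oxidation of the primary alcohol; the tertiary alcohol is inert and the neutral conditions should neither move the β,γ-alkene into conjugation nor epimerise C9.

Step 16
Reactants: 25 methyl acetoacetate; 26 malonyl dichloride
Product: 27 methyl 4-hydroxy-6-methyl-2-oxo-2H-pyran-5-carboxylate
Conditions: neat or CH2Cl2, rt → 40 °C
Reagents that add atoms: none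
Why: Malonyl dichloride–β-keto ester pyrone synthesis: one acyl chloride acylates the acetoacetate α-carbon and the other its enol oxygen, closing the 4-hydroxy-2-pyrone.

Step 17
Reactants: 24 C9 aldehyde; 27 hydroxypyrone
Product: 29 3-alkyl-4-hydroxy-2-pyrone, via alkylidene pyrandione 28 (not isolated)
Conditions: Hantzsch ester (1.2 equiv), L-proline (20 mol %), CH2Cl2, rt
Reagents that add atoms: none
Why: Three-component reductive Knoevenagel alkylation: C3 of the acidic hydroxypyrone condenses with the aldehyde and the Hantzsch ester reduces the alkylidene at once, so no bis-adduct forms and C9 is not touched.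

Step 18
Reactants: 29 3-alkyl-4-hydroxy-2-pyrone
Product: 30 2-methoxy-4-pyranone
Conditions: MeOTf (1.5 equiv), 2,6-di-tert-butyl-4-methylpyridine, CH2Cl2, 0 °C → rt
Reagents that add atoms: methyl triflate, COS(=O)(=O)C(F)(F)F
Why: O-methylation of a 4-hydroxy-2-pyrone by a hard methylating agent under non-anionic conditions should occur at the C2 carbonyl oxygen (the 4-OH is held in a hydrogen bond to the neighbouring ester), giving the 2-methoxy-4-pyranone after proton loss to the hindered base.

Step 19
Reactants: 30 2-methoxy-4-pyranone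
Product: 31 tertiary formate triethylsilyl ether
Conditions: acetic formic anhydride, pyridine, CH2Cl2, 0 °C → rt
Reagents that add atoms: acetic formic anhydride, CC(=O)OC=O
Why: Formylation with the mixed anhydride, which transfers formyl selectively, at the only free hydroxyl (the tertiary alcohol).

Step 20
Reactants: 31 tertiary formate triethylsilyl ether
Product: 32 CNP0292250.1
Conditions: HF·pyridine, pyridine, THF, 0 °C → rt
Reagents that add atoms: none
Why: Fluoride-mediated cleavage of the triethylsilyl ether under buffered, weakly acidic conditions that should leave the tertiary formate, ester, methoxypyranone and alkene intact.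

**Compound list**

1 | 3-(benzyloxy)propanal | O=CCCOCc1ccccc1 | starting material
2 | vinylmagnesium bromide | C=C[Mg]Br | starting material
3 | rac-5-(benzyloxy)pent-1-en-3-ol | C=CC(O)CCOCc1ccccc1 | intermediate
4 | 5-(benzyloxy)pent-1-en-3-one | C=CC(=O)CCOCc1ccccc1 | intermediate
5 | (Z)-5-(benzyloxy)-3-(tert-butyldimethylsilyloxy)penta-1,3-diene | C=C/C(O[Si](C)(C)C(C)(C)C)=C/COCc1ccccc1 | intermediate
6 | 3-methylcyclopent-2-en-1-one | CC1=CC(=O)CC1 | starting material
7 | rac-4-(benzyloxymethyl)-5-(tert-butyldimethylsilyloxy)-3a-methyl-2,3,3a,4,7,7a-hexahydroinden-1-one; 3a-CH3 cis to H-7a, 4-CH2OBn trans to 3a-CH3; racemic, the enantiomer carried on is drawn | CC(C)(C)[Si](C)(C)OC1=CC[C@H]2C(=O)CC[C@@]2(C)[C@H]1COCc3ccccc3 | intermediate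
8 | (2R,3R)-butane-2,3-diol | C[C@@H](O)[C@@H](C)O | starting material
9 | cis-4-(benzyloxymethyl)-3a-methyloctahydroinden-1-one, C5 ketal with (2R,3R)-butanediol; relative configuration as 7, single enantiomer | C[C@H]1OC2(O[C@@H]1C)CC[C@H]3C(=O)CC[C@@]3(C)[C@H]2COCc4ccccc4 | intermediate
10 | methyl pent-4-ynoate | C#CCCC(=O)OC | starting material
11 | methyl 4-iodopent-4-enoate | C=C(I)CCC(=O)OC | intermediate
12 | (5-methoxy-5-oxopent-1-en-2-yl)magnesium chloride, LiCl complex | C=C([Mg]Cl)CCC(=O)OC.[Li+].[Cl-] | intermediate (not isolated)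
13 | 1-hydroxy-1-(5-methoxy-5-oxopent-1-en-2-yl) derivative of 9; alkenyl cis to H-7a and 3a-CH3, OH trans | C[C@H]1OC2(O[C@@H]1C)CC[C@H]3[C@](O)(C(=C)CCC(=O)OC)CC[C@@]3(C)[C@H]2COCc4ccccc4 | intermediate (key-step precursor)
14 | O-protonated form of ketone 15 (hydroxycarbenium ion) | C[C@H]1OC2(O[C@@H]1C)CC[C@H]3[C@@](CBr)(CCC(=O)OC)C(=[OH+])CC[C@@]3(C)[C@H]2COCc4ccccc4 | intermediate (not isolated)
15 | cis-decal-3-one with 4-CH2Br (cis to H-5), 4-(3-methoxy-3-oxopropyl) (trans to H-5), C8 butanediol ketal, 9-CH2OBn (trans to H-5), 10-CH3 (cis to H-5) | C[C@H]1OC2(O[C@@H]1C)CC[C@H]3[C@@](CBr)(CCC(=O)OC)C(=O)CC[C@@]3(C)[C@H]2COCc4ccccc4 | intermediate (key-step product)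
16 | as 15 with 4-CH3 in place of 4-CH2Br | C[C@H]1OC2(O[C@@H]1C)CC[C@H]3[C@@](C)(CCC(=O)OC)C(=O)CC[C@@]3(C)[C@H]2COCc4ccccc4 | intermediate
17 | cis-decalin-3,8-dione with 4-CH3, 4-(3-methoxy-3-oxopropyl), 9-CH2OBn, 10-CH3 | O=C1CC[C@H]2[C@@](C)(CCC(=O)OC)C(=O)CC[C@@]2(C)[C@H]1COCc3ccccc3 | intermediate
18 | 8-methylidene analogue of 17 (C3 ketone kept) | C=C1CC[C@H]2[C@@](C)(CCC(=O)OC)C(=O)CC[C@@]2(C)[C@H]1COCc3ccccc3 | intermediate
19 | lithium C3 alkoxide from 18; O-3 trans to H-5, cis to the C4 chain | C=C1CC[C@H]2[C@@](C)(CCC(=O)OC)[C@@H]([O-])CC[C@@]2(C)[C@H]1COCc3ccccc3.[Li+] | intermediate (not isolated)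
20 | 3-O-triethylsilyl ether of the C3 alcohol, methyl ester chain | C=C1CC[C@H]2[C@@](C)(CCC(=O)OC)[C@@H](O[Si](CC)(CC)CC)CC[C@@]2(C)[C@H]1COCc3ccccc3 | intermediate
21 | as 20 with a 3-oxobutyl chain on C4 | C=C1CC[C@H]2[C@@](C)(CCC(C)=O)[C@@H](O[Si](CC)(CC)CC)CC[C@@]2(C)[C@H]1COCc3ccccc3 | intermediate (not isolated)
22 | as 20 with a 3-hydroxy-3-methylbutyl chain on C4 | C=C1CC[C@H]2[C@@](C)(CCC(C)(C)O)[C@@H](O[Si](CC)(CC)CC)CC[C@@]2(C)[C@H]1COCc3ccccc3 | intermediate
23 | as 22 with 9-CH2OH | C=C1CC[C@H]2[C@@](C)(CCC(C)(C)O)[C@@H](O[Si](CC)(CC)CC)CC[C@@]2(C)[C@H]1CO | intermediate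
24 | as 22 with 9-CHO | C=C1CC[C@H]2[C@@](C)(CCC(C)(C)O)[C@@H](O[Si](CC)(CC)CC)CC[C@@]2(C)[C@H]1C=O | intermediate
25 | methyl acetoacetate | COC(=O)CC(C)=O | starting material
26 | malonyl dichloride | O=C(Cl)CC(=O)Cl | starting material
27 | methyl 4-hydroxy-6-methyl-2-oxo-2H-pyran-5-carboxylate | COC(=O)C1=C(C)OC(=O)C=C1O | intermediate
28 | Knoevenagel adduct: 3-alkylidene-pyran-2,4-dione on C11 (alkene geometry not defined, mixture) | C=C1CC[C@H]2[C@@](C)(CCC(C)(C)O)[C@@H](O[Si](CC)(CC)CC)CC[C@@]2(C)[C@H]1C=C3C(=O)OC(C)=C(C(=O)OC)C3=O | intermediate (not isolated)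
29 | C11 linked to C3 of the 4-hydroxy-5-methoxycarbonyl-6-methyl-2-pyrone; decalin as 22 | C=C1CC[C@H]2[C@@](C)(CCC(C)(C)O)[C@@H](O[Si](CC)(CC)CC)CC[C@@]2(C)[C@H]1CC3=C(O)C(C(=O)OC)=C(C)OC3=O | intermediate
30 | as 29 with the pyrone as 2-methoxy-4-pyranone | C=C1CC[C@H]2[C@@](C)(CCC(C)(C)O)[C@@H](O[Si](CC)(CC)CC)CC[C@@]2(C)[C@H]1Cc3c(OC)oc(C)c(C(=O)OC)c3=O | intermediate
31 | as 30 with the tertiary alcohol as formate | C=C1CC[C@H]2[C@@](C)(CCC(C)(C)OC=O)[C@@H](O[Si](CC)(CC)CC)CC[C@@]2(C)[C@H]1Cc3c(OC)oc(C)c(C(=O)OC)c3=O | intermediate
32 | CNP0292250.1: 10-CH3 and 4-CH3 cis to H-5; C4 chain, 3-OH and 9-CH2(pyranone) trans to H-5 | C=C1CC[C@H]2[C@@](C)(CCC(C)(C)OC=O)[C@@H](O)CC[C@@]2(C)[C@H]1Cc1c(OC)oc(C)c(C(=O)OC)c1=O | target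

**Step count and risks**

Total steps: 20. Longest linear sequence: 18 (steps 1–5, 7–15, 17–20); steps 6 and 16 are side branches.

Most likely to fail:

1. Step 8. What may go wrong: poor facial selectivity at the alkene carbon (the two rotamers about the C1–alkene bond reacting at similar rates, giving the C4 epimer), or capture of the bromonium ion by the ester carbonyl. Fallback: the quaternary centre is set in a separate, reagent-controlled step and transferred stereospecifically. Alcohol 13 is epoxidised with a chiral hafnium(IV)–bis(hydroxamic acid) catalyst and cumene hydroperoxide, the ligand enantiomer being chosen for the needed alkene face, to give epoxy alcohol F1. ZnBr2 in CH2Cl2 then triggers the 2,3-epoxy-alcohol semipinacol shift, in which C7a attacks the tertiary epoxide carbon anti to its C–O bond with inversion, to give hydroxymethyl ketone F2. An Appel reaction (PPh3, CBr4) converts F2 into 15, where the route is rejoined.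

2. Step 17. What may go wrong: amine-induced isomerisation of the β,γ-unsaturated aldehyde (alkene migration, C9 epimerisation), or slow condensation at the hindered α-branched aldehyde. Fallback: the bond is made by organometallic addition and the extra oxygen is removed afterwards. Hydroxypyrone 27 is O-methylated with MeOTf to 2-methoxy-4-pyranone F3 and iodinated with NIS to iodopyranone F4. Iodine–magnesium exchange (i-PrMgCl·LiCl, −40 °C) gives pyranylmagnesium chloride F5, which adds to aldehyde 24 to give carbinol F6 (mixture at C11, which does not matter). The secondary hydroxyl is converted into phenyl thionocarbonate F7 (PhOC(S)Cl, pyridine, DMAP), and Barton–McCombie reduction (Bu3SnH, AIBN) gives 30, where the route is rejoined.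

3. Step 4. What may go wrong: loss of the allylic benzyloxy group from the diene under the strong acid catalyst (vinylogous elimination), or no cycloaddition with the unactivated β-methyl enone. Fallback: the dienophile is activated instead, so that a mild Lewis acid suffices. Enone 6 is α-iodinated (I2, pyridine) to iodo enone F8, and palladium-catalysed methoxycarbonylation (CO, MeOH, Et3N) gives keto ester F9. Its Diels–Alder reaction with 5 (ZnCl2, CH2Cl2, −40 °C) gives adduct F10, which is ketalised and resolved as in step 5 to ketal ester F11. Krapcho demethoxycarbonylation (LiCl, wet DMSO, 150 °C), with protonation to the more stable cis fusion, gives 9, where the route is rejoined.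

**Further compounds**

F1 | step 8 | epoxy alcohol from 13 (2-substituted oxirane on C1; configuration set for anti migration of C7a) | C[C@H]1OC2(O[C@@H]1C)CC[C@H]3[C@](O)([C@]4(CCC(=O)OC)CO4)CC[C@@]3(C)[C@H]2COCc5ccccc5
F2 | step 8 | 4-(hydroxymethyl) analogue of 15 | C[C@H]1OC2(O[C@@H]1C)CC[C@H]3[C@@](CO)(CCC(=O)OC)C(=O)CC[C@@]3(C)[C@H]2COCc4ccccc4
F3 | step 17 | methyl 6-methoxy-2-methyl-4-oxo-4H-pyran-3-carboxylate | COC(=O)c1c(C)oc(OC)cc1=O
F4 | step 17 | methyl 5-iodo-6-methoxy-2-methyl-4-oxo-4H-pyran-3-carboxylate | COC(=O)c1c(C)oc(OC)c(I)c1=O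
F5 | step 17 | pyranylmagnesium chloride from F4 | COC(=O)c1c(C)oc(OC)c([Mg]Cl)c1=O
F6 | step 17 | C11 carbinol from 24 and F5 (mixture at C11) | C=C1CC[C@H]2[C@@](C)(CCC(C)(C)O)[C@@H](O[Si](CC)(CC)CC)CC[C@@]2(C)[C@H]1C(O)c3c(OC)oc(C)c(C(=O)OC)c3=O
F7 | step 17 | O-phenyl thionocarbonate of F6 | C=C1CC[C@H]2[C@@](C)(CCC(C)(C)O)[C@@H](O[Si](CC)(CC)CC)CC[C@@]2(C)[C@H]1C(OC(=S)Oc4ccccc4)c3c(OC)oc(C)c(C(=O)OC)c3=O
F8 | step 4 | 2-iodo-3-methylcyclopent-2-en-1-one | CC1=C(I)C(=O)CC1
F9 | step 4 | methyl 2-methyl-5-oxocyclopent-1-ene-1-carboxylate | COC(=O)C1=C(C)CCC1=O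
F10 | step 4 | rac-7a-methoxycarbonyl analogue of 7 (one enantiomer drawn) | CC(C)(C)[Si](C)(C)OC1=CC[C@@]2(C(=O)OC)C(=O)CC[C@@]2(C)[C@H]1COCc3ccccc3
F11 | step 4 | 7a-methoxycarbonyl analogue of 9 | C[C@H]1OC2(O[C@@H]1C)CC[C@@]3(C(=O)OC)C(=O)CC[C@@]3(C)[C@H]2COCc4ccccc4
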